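**Retrosynthetic overview**
1. Target 11 ⇐ 9: the angelate goes on last, onto the only free hydroxyl (C3) of the 15,18-bis-silylated triol, followed by fluoride deprotection.
2. Triol 8 ⇐ bicyclic methyl ketone 6: C13=C14–C15 by Horner–Wadsworth–Emmons olefination and hydride reduction.
3. Key disconnection 6 ⇐ 3: the C4–C5 and C9–C10 bonds and the C8=C17 alkene come from one Cp2TiCl-mediated radical cascade of an acyclic epoxy dienone; ring A closes first, ring B second, in the same operation.
4. 3 ⇐ 1: terminal allylic hydroxylation and Sharpless epoxidation of all-E farnesylacetone; the epoxide CH carbon becomes C3 and controls C4, C5, C9 and C10.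

Assumption: isomerically pure (5E,9E)-farnesylacetone is bought (a commercial 5E/5Z mixture would be fractionated once before use); labdane numbering is used for all bicyclic compounds.

**Route**

Step 1
Reactants: 1 (5E,9E)-farnesylacetone [(5E,9E)-6,10,14-trimethylpentadeca-5,9,13-trien-2-one]
Product: 2 (5E,9E,13E)-15-hydroxy-6,10,14-trimethylpentadeca-5,9,13-trien-2-one
Conditions: SeO2 (0.3 equiv), t-BuOOH (70% aq, 3 equiv), salicylic acid (0.1 equiv), CH2Cl2, 0 °C to rt, stopped at about 60% conversion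
Reagents that add atoms: selenium dioxide, O=[Se]=O; tert-butyl hydroperoxide, CC(C)(C)OO
Why: Sharpless–Umbreit catalytic SeO2 allylic oxidation (ene reaction, then [2,3]-sigmatropic shift) hydroxylates the E-methyl of the terminal, most accessible trisubstituted alkene and gives the E-allylic alcohol, while the ketone and the inner alkenes are left alone at this temperature (enal by-product and recovered 1 are separated).

Step 2
Reactants: 2 (5E,9E,13E)-15-hydroxy-6,10,14-trimethylpentadeca-5,9,13-trien-2-one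
Product: 3 (5E,9E)-12-[(2R,3R)-3-(hydroxymethyl)-3-methyloxiran-2-yl]-6,10-dimethyldodeca-5,9-dien-2-one
Conditions: Ti(OiPr)4 (10 mol%), D-(−)-diethyl tartrate (12 mol%), t-BuOOH (2 equiv, in decane), 4 Å molecular sieves, CH2Cl2, −20 °C
Reagents that add atoms: tert-butyl hydroperoxide, CC(C)(C)OO
Why: Katsuki–Sharpless asymmetric epoxidation is directed by the allylic hydroxyl, so only the C13=C14 alkene reacts, and D-(−)-diethyl tartrate gives the (2R,3R)-epoxide (high ee is typical for E-2-methylalk-2-en-1-ols), whose CH carbon becomes C3 (R) of the target.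

Step 3
Reactants: 3 (5E,9E)-12-[(2R,3R)-3-(hydroxymethyl)-3-methyloxiran-2-yl]-6,10-dimethyldodeca-5,9-dien-2-one
Product: 6 (3R,4S,5S,9R,10S)-3,18-dihydroxy-14,15-dinorlabd-8(17)-en-13-one, via epoxy alcohol trimethylsilyl ether 4 (not isolated), via bicyclic bis(trimethylsilyl) ether 5 (not isolated)
Conditions: Me3SiCl (4 equiv), 2,4,6-collidine (7 equiv), THF, rt, 30 min; then Cp2TiCl2 (0.2 equiv), Mn dust (8 equiv), rt, 16 h; filter; 1 M aq HCl, THF, rt, 20 min
Reagents that add atoms: none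
Why: Nugent–RajanBabu epoxide homolysis by Cp2TiCl (trivalent titanium) at the quaternary carbon starts a radical polyene cyclisation in which ring A and then ring B close by 6-endo attack through chair–chair transition states (equatorial C3–O fixes the trans-decalin at C5/C10 and the equatorial side chain at C9, and the larger CH2OSiMe3 group takes the equatorial site at C4), the final tertiary C8 radical is turned by Cp2TiCl into the exocyclic C8=C17 alkene, the unactivated methyl ketone is not attacked, and the acidic work-up removes both Me3Si groups.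

Step 4
Reactants: 6 (3R,4S,5S,9R,10S)-3,18-dihydroxy-14,15-dinorlabd-8(17)-en-13-one
Product: 7 ethyl (3R,4S,5S,9R,10S,13E)-3,18-dihydroxylabda-8(17),13-dien-15-oate
Conditions: (EtO)2P(O)CH2CO2Et (3 equiv), NaH (3 equiv), THF, 0 °C, 30 min; add 6, rt to 50 °C, 16 h; chromatography removes the 13Z isomer
Reagents that add atoms: triethyl phosphonoacetate, CCOC(=O)CP(=O)(OCC)OCC
Why: Horner–Wadsworth–Emmons olefination of the methyl ketone with the pre-formed sodium phosphonate (too weak a base to deprotonate the free diol) gives mainly the thermodynamically preferred 13E-enoate (about 6:1 E/Z expected).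

Step 5
Reactants: 7 ethyl (3R,4S,5S,9R,10S,13E)-3,18-dihydroxylabda-8(17),13-dien-15-oate
Product: 8 (3R,4S,5S,9R,10S,13E)-labda-8(17),13-diene-3,15,18-triol
Conditions: i-Bu2AlH (5 equiv), CH2Cl2, −78 to 0 °C; aq potassium sodium tartrate (KNaC4H4O6)
Reagents that add atoms: none
Why: i-Bu2AlH 1,2-reduction of the conjugated ester gives the allylic alcohol without touching either alkene or any stereocentre (two equivalents are used up by the free hydroxyls).

Step 6
Reactants: 8 (3R,4S,5S,9R,10S,13E)-labda-8(17),13-diene-3,15,18-triol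
Product: 9 (3R,4S,5S,9R,10S,13E)-15,18-bis[(tert-butyldimethylsilyl)oxy]labda-8(17),13-dien-3-ol
Conditions: TBSCl (2.2 equiv), imidazole (5 equiv), DMF, 0 °C to rt
Reagents that add atoms: tert-butyldimethylsilyl chloride, CC(C)(C)[Si](C)(C)Cl
Why: Selective silylation by steric rate difference: both primary hydroxyls (allylic C15, neopentylic C18) react with TBSCl/imidazole, while the secondary C3 hydroxyl next to the quaternary C4 stays free.

Step 7
Reactants: 9 (3R,4S,5S,9R,10S,13E)-15,18-bis[(tert-butyldimethylsilyl)oxy]labda-8(17),13-dien-3-ol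
Product: 10 (3R,4S,5S,9R,10S,13E)-15,18-bis[(tert-butyldimethylsilyl)oxy]labda-8(17),13-dien-3-yl (2Z)-2-methylbut-2-enoate
Conditions: LiN(SiMe3)2 (1.3 equiv), THF, −20 °C, 15 min; angelic anhydride (1.5 equiv), −20 to 0 °C; H2O
Reagents that add atoms: angelic anhydride [(2Z)-2-methylbut-2-enoic anhydride], C/C=C(/C)C(=O)OC(=O)/C(C)=C\C
Why: O-acylation of the lithium alkoxide with angelic anhydride (stereoconservative angeloylation) esterifies the only free hydroxyl, and because no nucleophilic catalyst is present the Z-alkene is not isomerised to the tiglate.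

Step 8
Reactants: 10 (3R,4S,5S,9R,10S,13E)-15,18-bis[(tert-butyldimethylsilyl)oxy]labda-8(17),13-dien-3-yl (2Z)-2-methylbut-2-enoate
Product: 11 (3R,4S,5S,9R,10S,13E)-15,18-dihydroxylabda-8(17),13-dien-3-yl (2Z)-2-methylbut-2-enoate
Conditions: HF·pyridine, pyridine, THF, 0 °C to rt
Reagents that add atoms: none
Why: Fluoride-mediated desilylation under buffered, mildly acidic conditions cleaves both primary silyl ethers and leaves the angelate, its Z-geometry and its position unchanged (no base is present to drive a 3-O to 18-O acyl shift).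

**Compound list**

1 | (5E,9E)-6,10,14-trimethylpentadeca-5,9,13-trien-2-one (all-E farnesylacetone) | CC(=O)CC/C=C(\C)CC/C=C(\C)CCC=C(C)C | starting material
2 | (5E,9E,13E)-15-hydroxy-6,10,14-trimethylpentadeca-5,9,13-trien-2-one | CC(=O)CC/C=C(\C)CC/C=C(\C)CC/C=C(\C)CO | intermediate
3 | (5E,9E)-12-[(2R,3R)-3-(hydroxymethyl)-3-methyloxiran-2-yl]-6,10-dimethyldodeca-5,9-dien-2-one | CC(=O)CC/C=C(\C)CC/C=C(\C)CC[C@H]1O[C@]1(C)CO | intermediate
4 | (5E,9E)-6,10-dimethyl-12-[(2R,3R)-3-methyl-3-[(trimethylsilyloxy)methyl]oxiran-2-yl]dodeca-5,9-dien-2-one | CC(=O)CC/C=C(\C)CC/C=C(\C)CC[C@H]1O[C@]1(C)CO[Si](C)(C)C | intermediate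
5 | (3R,4S,5S,9R,10S)-3,18-bis(trimethylsilyloxy)-14,15-dinorlabd-8(17)-en-13-one | C=C1CC[C@H]2[C@@](C)(CC[C@@H](O[Si](C)(C)C)[C@]2(C)CO[Si](C)(C)C)[C@@H]1CCC(C)=O | intermediate
6 | (3R,4S,5S,9R,10S)-3,18-dihydroxy-14,15-dinorlabd-8(17)-en-13-one; systematic: 4-[(1R,4aS,5S,6R,8aS)-6-hydroxy-5-(hydroxymethyl)-5,8a-dimethyl-2-methylidenedecahydronaphthalen-1-yl]butan-2-one; trans-decalin, 3-OH and 4-CH2OH equatorial | C=C1CC[C@H]2[C@@](C)(CC[C@@H](O)[C@]2(C)CO)[C@@H]1CCC(C)=O | intermediate
7 | ethyl (3R,4S,5S,9R,10S,13E)-3,18-dihydroxylabda-8(17),13-dien-15-oate | C=C1CC[C@H]2[C@@](C)(CC[C@@H](O)[C@]2(C)CO)[C@@H]1CC/C(C)=C/C(=O)OCC | intermediate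
8 | (3R,4S,5S,9R,10S,13E)-labda-8(17),13-diene-3,15,18-triol | C=C1CC[C@H]2[C@@](C)(CC[C@@H](O)[C@]2(C)CO)[C@@H]1CC/C(C)=C/CO | intermediate
9 | (3R,4S,5S,9R,10S,13E)-15,18-bis[(tert-butyldimethylsilyl)oxy]labda-8(17),13-dien-3-ol | C=C1CC[C@H]2[C@@](C)(CC[C@@H](O)[C@]2(C)CO[Si](C)(C)C(C)(C)C)[C@@H]1CC/C(C)=C/CO[Si](C)(C)C(C)(C)C | intermediate
10 | (3R,4S,5S,9R,10S,13E)-15,18-bis[(tert-butyldimethylsilyl)oxy]labda-8(17),13-dien-3-yl (2Z)-2-methylbut-2-enoate | C=C1CC[C@H]2[C@@](C)(CC[C@@H](OC(=O)/C(C)=C\C)[C@]2(C)CO[Si](C)(C)C(C)(C)C)[C@@H]1CC/C(C)=C/CO[Si](C)(C)C(C)(C)C | intermediate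
11 | (3R,4S,5S,9R,10S,13E)-15,18-dihydroxylabda-8(17),13-dien-3-yl (2Z)-2-methylbut-2-enoate (ent-labdane series; CNP0118197.1) | C=C1CC[C@H]2[C@@](C)(CC[C@@H](OC(=O)/C(C)=C\C)[C@]2(C)CO)[C@@H]1CC/C(C)=C/CO | target

**Step count**

Total steps: 8. Longest linear sequence: 8 steps (1 to 11, fully linear).

**Three steps most likely to fail, with fallbacks**

Step 3 (radical bicyclisation). The risks are termination after ring A only, weak control at C4 because the radical carbon is planar, and loss of the epoxy alcohol. The fallback sets out from 3 and comes back at 9; it closes the rings by a polar, stereospecific epoxide opening after the chain has been completed. Compound 3 is silylated (TBSCl, imidazole) to the epoxy ketone tert-butyldimethylsilyl ether F1. The ketone is then homologated (triethyl phosphonoacetate, NaH) to the ethyl epoxy trienoate F2. F2 is cyclised with MeAlCl2 (CH2Cl2, −78 °C): the C5=C10 alkene attacks the quaternary epoxide carbon from the back, so the E-geometry of the former allylic alcohol is transferred directly into an equatorial CH2OSi group. The electron-poor enoate alkene cannot join the cascade, which therefore stops at the bicyclic hydroxy enoate F3; its 8(17)-ene is separated from ring-alkene isomers on AgNO3-impregnated silica. Reduction with i-Bu2AlH gives the 3,15-diol 18-silyl ether F4, and TBSCl/imidazole (1.1 equiv, 0 °C) silylates the primary allylic hydroxyl to rejoin the route at 9.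

Step 4 (olefination of a methyl ketone). The risks are a modest E/Z ratio and a sluggish reaction beside a free diol. The fallback sets out from 6 and comes back at 8; it builds the alkene by stereospecific carbometalation. Compound 6 is bis-silylated (TBSOTf, 2,6-lutidine) to the bis(tert-butyldimethylsilyl) ether ketone F5. LiN(i-Pr)2 and then ClP(O)(OEt)2 give the terminal enol diethyl phosphate F6, which a further 2.2 equiv of LiN(i-Pr)2 eliminates to the terminal alkyne F7. Negishi carboalumination (Me3Al, Cp2ZrCl2 cat.; then paraformaldehyde) adds CH3 and CH2OH syn across the alkyne and gives only the 13E-allylic alcohol bis-silyl ether F8. Bu4NF (THF, 50 °C) removes both silyl groups to give 8.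

Step 7 (angeloylation). The risks are slow acylation of a hindered alcohol next to a quaternary carbon, Z to E isomerisation of the acyl group, and a silyl shift in the alkoxide that would send the ester to O18. The fallback sets out from 9 and comes back at 10; it forms the ester bond first with an unhindered saturated acid and makes the Z-alkene afterwards. Compound 9 is esterified under neutral carbodiimide conditions (DCC, DMAP cat.) with 2-[bis(2,2,2-trifluoroethoxy)phosphoryl]propanoic acid to give the 3-O-(2-phosphonopropanoyl) ester F9. A Still–Gennari olefination (KN(SiMe3)2, 18-crown-6, CH3CHO, THF, −78 °C) then delivers the Z-configured 2-methylbut-2-enoate 10.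

**Further compounds**

F1 | step 3 | (5E,9E)-12-[(2R,3R)-3-[(tert-butyldimethylsilyloxy)methyl]-3-methyloxiran-2-yl]-6,10-dimethyldodeca-5,9-dien-2-one | CC(=O)CC/C=C(\C)CC/C=C(\C)CC[C@H]1O[C@]1(C)CO[Si](C)(C)C(C)(C)C
F2 | step 3 | ethyl (2E,6E,10E)-13-[(2R,3R)-3-[(tert-butyldimethylsilyloxy)methyl]-3-methyloxiran-2-yl]-3,7,11-trimethyltrideca-2,6,10-trienoate | CCOC(=O)/C=C(\C)CC/C=C(\C)CC/C=C(\C)CC[C@H]1O[C@]1(C)CO[Si](C)(C)C(C)(C)C
F3 | step 3 | ethyl (3R,4S,5S,9R,10S,13E)-18-[(tert-butyldimethylsilyl)oxy]-3-hydroxylabda-8(17),13-dien-15-oate | C=C1CC[C@H]2[C@@](C)(CC[C@@H](O)[C@]2(C)CO[Si](C)(C)C(C)(C)C)[C@@H]1CC/C(C)=C/C(=O)OCC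
F4 | step 3 | (3R,4S,5S,9R,10S,13E)-18-[(tert-butyldimethylsilyl)oxy]labda-8(17),13-diene-3,15-diol | C=C1CC[C@H]2[C@@](C)(CC[C@@H](O)[C@]2(C)CO[Si](C)(C)C(C)(C)C)[C@@H]1CC/C(C)=C/CO
F5 | step 4 | (3R,4S,5S,9R,10S)-3,18-bis[(tert-butyldimethylsilyl)oxy]-14,15-dinorlabd-8(17)-en-13-one | C=C1CC[C@H]2[C@@](C)(CC[C@@H](O[Si](C)(C)C(C)(C)C)[C@]2(C)CO[Si](C)(C)C(C)(C)C)[C@@H]1CCC(C)=O
F6 | step 4 | diethyl (3R,4S,5S,9R,10S)-3,18-bis[(tert-butyldimethylsilyl)oxy]-14,15-dinorlabda-8(17),13(16)-dien-13-yl phosphate | C=C1CC[C@H]2[C@@](C)(CC[C@@H](O[Si](C)(C)C(C)(C)C)[C@]2(C)CO[Si](C)(C)C(C)(C)C)[C@@H]1CCC(=C)OP(=O)(OCC)OCC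
F7 | step 4 | terminal alkyne: (3R,4S,5S,9R,10S)-3,18-bis[(tert-butyldimethylsilyl)oxy]-9-(but-3-yn-1-yl) bicyclic core [C9–CH2CH2–C≡CH, 8(17)-ene retained] | C=C1CC[C@H]2[C@@](C)(CC[C@@H](O[Si](C)(C)C(C)(C)C)[C@]2(C)CO[Si](C)(C)C(C)(C)C)[C@@H]1CCC#C
F8 | step 4 | (3R,4S,5S,9R,10S,13E)-3,18-bis[(tert-butyldimethylsilyl)oxy]labda-8(17),13-dien-15-ol | C=C1CC[C@H]2[C@@](C)(CC[C@@H](O[Si](C)(C)C(C)(C)C)[C@]2(C)CO[Si](C)(C)C(C)(C)C)[C@@H]1CC/C(C)=C/CO
F9 | step 7 | (3R,4S,5S,9R,10S,13E)-15,18-bis[(tert-butyldimethylsilyl)oxy]labda-8(17),13-dien-3-yl 2-[bis(2,2,2-trifluoroethoxy)phosphoryl]propanoate | C=C1CC[C@H]2[C@@](C)(CC[C@@H](OC(=O)C(C)P(=O)(OCC(F)(F)F)OCC(F)(F)F)[C@]2(C)CO[Si](C)(C)C(C)(C)C)[C@@H]1CC/C(C)=C/CO[Si](C)(C)C(C)(C)C
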